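**Plan**

- Numbering: unit 1 is the 7-methoxyflavone bound through C8 (plain numbers, ring B primed). Unit 2 is the flavone bound through C6'' (double primes, ring B triple primes).
- Cuts, in retrosynthetic order: C4–C4a in ring C of unit 1 (leaving a 3-aryloxy-3-arylacrylic acid), then the enol ether bond O1–C2, then the biaryl bond C8–C6''.
- Enabling feature: in ring A of unit 1, the O1-bearing carbon C8a has two neighbours, C8 (taken by the biaryl bond) and C4a (a free CH). C4a lies ortho to the oxygens on C8a and C5 and para to the one on C7, so a C4 acyl cation hung on O1 meets a single reachable, very electron-rich carbon.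
- Forward order: the three rings of unit 2 come with apigenin. Ring A of unit 1 (from 3,5-dimethoxyphenol) is attached by Suzuki coupling. Ring B of unit 1 and C2–C4 arrive with an arylpropiolate by phenol addition. Ring C of unit 1 closes last, and BCl3 then frees five phenols and leaves the 7-methyl ether.
- Stereochemistry: the target has no stereocentre, so none is set. The only stereo-element on the way is the enol ether double bond, and acid levels it during the ring closure.

Key step: step 11

Assumption: the target is drawn without a defined sense of the C8–C6'' axis, so the biaryl is made as the racemate; the enol ethers are drawn as the Z isomers expected from anti addition, and any E isomer is carried along because it converges in the ring closure.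

**Step 1**
Reactants: 1 apigenin
Product: 2 7,4'-di-O-benzylapigenin
Conditions: BnBr (2.2 equiv), K2CO3, DMF, rt → 40 °C
Reagents that add atoms: benzyl bromide, BrCc1ccccc1
Why: Williamson ether synthesis in which the two acidic, unhindered phenols at C7 and C4' are alkylated, while the 5-OH, held in a hydrogen bond to the C4 carbonyl, is left untouched by a limited amount of halide under mild carbonate conditions.

**Step 2**
Reactants: 2 7,4'-di-O-benzylapigenin
Product: 3 7,4'-di-O-benzyl-6-iodoapigenin
Conditions: BnMe3N·ICl2 (1.05 equiv), CaCO3, CH2Cl2–MeOH, rt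
Reagents that add atoms: benzyltrimethylammonium dichloroiodate, C[N+](C)(C)Cc1ccccc1.Cl[I-]Cl
Why: Electrophilic aromatic iodination; 5-hydroxy-7-alkoxyflavones are known to take up iodine from this reagent at C6, the carbon ortho to the free phenol, whereas C8 becomes the preferred site once the 5-oxygen is alkylated, which is why iodine goes in before the third benzyl group.

**Step 3**
Reactants: 3 7,4'-di-O-benzyl-6-iodoapigenin
Product: 4 5,7,4'-tri-O-benzyl-6-iodoapigenin
Conditions: BnBr (excess), K2CO3, DMF, 70 °C
Reagents that add atoms: benzyl bromide, BrCc1ccccc1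
Why: Williamson ether synthesis under more forcing conditions, which break the hydrogen bond of the 5-OH and cap it so that no acidic or chelating group interferes with the cross-coupling and the later phenol addition; the aryl iodide is inert to carbonate.

**Step 4**
Reactants: 5 3,5-dimethoxyphenol
Product: 6 1,3-dimethoxy-5-(methoxymethoxy)benzene
Conditions: MOMCl, iPr2NEt, CH2Cl2, 0 °C → rt
Reagents that add atoms: chloromethyl methyl ether, COCCl
Why: O-alkylation of the phenol with an α-chloro ether (MOM protection), chosen because the acetal directs the next lithiation and can later be removed by mild acid beside benzyl ethers.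

**Step 5**
Reactants: 6 1,3-dimethoxy-5-(methoxymethoxy)benzene
Product: 8 2-[2,4-dimethoxy-6-(methoxymethoxy)phenyl]-4,4,5,5-tetramethyl-1,3,2-dioxaborolane, via aryllithium 7 (not isolated)
Conditions: n-BuLi, THF, 0 °C → rt; iPrOBpin, −78 °C → rt; H2O
Reagents that add atoms: n-butyllithium, [Li]CCCC (lithium, held in 7 only); 2-isopropoxy-4,4,5,5-tetramethyl-1,3,2-dioxaborolane, CC(C)OB1OC(C)(C)C(C)(C)O1
Why: Directed ortho-metalation followed by borylation: the chelating OMOM group is the stronger director and acts together with the adjacent OMe, so lithium should settle on one of the two equivalent carbons between OMOM and OMe rather than between the two OMe groups, the borate ester traps it, and a minor regioisomer would be removed by chromatography.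

**Step 6**
Reactants: 4 5,7,4'-tri-O-benzyl-6-iodoapigenin; 8 2-[2,4-dimethoxy-6-(methoxymethoxy)phenyl]-4,4,5,5-tetramethyl-1,3,2-dioxaborolane
Product: 9 5,7,4'-tri-O-benzyl-6-[2,4-dimethoxy-6-(methoxymethoxy)phenyl]apigenin
Conditions: Pd(OAc)2 (cat.), SPhos, K3PO4, toluene–H2O, 100 °C; 8 in excess
Reagents that add atoms: none
Why: Suzuki–Miyaura coupling: the bulky, electron-rich biarylphosphine SPhos gives a monoligated zerovalent palladium species that inserts into the flanked C–I bond and still allows transmetalation and reductive elimination to a tetra-ortho-oxygenated biaryl, and the excess of 8 makes up for protodeboronation.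

**Step 7**
Reactants: 9 5,7,4'-tri-O-benzyl-6-[2,4-dimethoxy-6-(methoxymethoxy)phenyl]apigenin
Product: 10 5,7,4'-tri-O-benzyl-6-(2-hydroxy-4,6-dimethoxyphenyl)apigenin
Conditions: aq HCl (2 M), THF–MeOH, 40 °C
Reagents that add atoms: none
Why: Acid-catalysed acetal hydrolysis, mild enough that the aryl benzyl ethers (including the more labile one next to the carbonyl) and the flavone remain.

**Step 8**
Reactants: 11 1-(benzyloxy)-4-ethynylbenzene
Product: 13 allyl 3-[4-(benzyloxy)phenyl]propiolate, via lithium acetylide 12 (not isolated)
Conditions: n-BuLi, THF, −78 °C; ClCO2CH2CH=CH2, −78 → 0 °C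
Reagents that add atoms: n-butyllithium, [Li]CCCC (lithium, held in 12 only); allyl chloroformate, C=CCOC(=O)Cl
Why: Deprotonation of the terminal alkyne and acylation of the acetylide with a chloroformate, a standard entry to arylpropiolates; the allyl ester is chosen because it can later be removed without hydroxide or acid.

**Step 9**
Reactants: 10 5,7,4'-tri-O-benzyl-6-(2-hydroxy-4,6-dimethoxyphenyl)apigenin; 13 allyl 3-[4-(benzyloxy)phenyl]propiolate
Product: 14 allyl (Z)-3-[4-(benzyloxy)phenyl]-3-[2-(5'',7'',4'''-tri-O-benzylapigenin-6''-yl)-3,5-dimethoxyphenoxy]acrylate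
Conditions: Cs2CO3 (0.3 equiv), DMF, 70 °C
Reagents that add atoms: none
Why: Oxa-Michael addition of a phenoxide to an alkynoate (the first half of the phenol–arylpropiolate flavone synthesis): the caesium phenoxide attacks the β-carbon and the allenolate is protonated anti by further phenol, which places the aryloxy and ester groups cis (Z) and regenerates the base.

**Step 10**
Reactants: 14 allyl (Z)-3-[4-(benzyloxy)phenyl]-3-[2-(5'',7'',4'''-tri-O-benzylapigenin-6''-yl)-3,5-dimethoxyphenoxy]acrylate
Product: 15 (Z)-3-[4-(benzyloxy)phenyl]-3-[2-(5'',7'',4'''-tri-O-benzylapigenin-6''-yl)-3,5-dimethoxyphenoxy]acrylic acid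
Conditions: Pd(PPh3)4 (cat.), PhNHMe, THF, rt
Reagents that add atoms: none
Why: Tsuji–Trost deallylation: zerovalent palladium ionises the allyl ester and the weakly nucleophilic N-methylaniline takes up the allyl group, so the acid is released under near-neutral conditions that spare the enol ether (prone to addition–elimination with hydroxide or strong amines), the flavone and the benzyl ethers.

**Step 11**
Reactants: 15 (Z)-3-[4-(benzyloxy)phenyl]-3-[2-(5'',7'',4'''-tri-O-benzylapigenin-6''-yl)-3,5-dimethoxyphenoxy]acrylic acid
Product: 17 4',5'',7'',4'''-tetra-O-benzyl-5,7-di-O-methylagathisflavone (protected target), via mixed trifluoroacetic anhydride 16 (not isolated)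
Conditions: (CF3CO)2O (2 equiv), CH2Cl2, 0 °C → rt
Reagents that add atoms: trifluoroacetic anhydride, O=C(OC(=O)C(F)(F)F)C(F)(F)F (its acyl group stands in 16 only and is gone in 17)
Why: The acid exchanges with (CF3CO)2O to give mixed anhydride 16, whose trifluoroacetate leaves readily because the acyl cation is conjugated with the enol ether oxygen and the para-benzyloxyphenyl group; C4a attacks this cation (or 16 itself), and loss of the C4a proton restores ring A and leaves the new C4–C4a bond. The closest known reaction is the intramolecular Friedel–Crafts acylation of 3-aryloxycinnamic acids to flavones, and activation by (CF3CO)2O is established for electron-rich aryloxy acids on the way to chromanones and xanthones. The one ring formed, pyranone ring C of unit 1, closes as a six-membered ring in exo mode at the acyl carbon (6-exo-dig on the acylium ion, 6-exo-trig on 16), with C2=C3 and C8a–C4a inside the new ring. No stereocentre arises; only the Z isomer can reach C4a, and the trifluoroacetic acid released equilibrates any E isomer by reversible protonation at C3, so both drain to 17. The step needs site selectivity on ring A, and the substrate secures it: of the two carbons next to C8a, C8 carries the biaryl bond, C6 is out of reach of the three-atom tether, and C4a is pushed by three oxygen donors. Chemoselectivity rests on rate, since closure onto the trioxygenated ring should run at or below room temperature, where the benzyl ethers, the carbonyl-deactivated ring A of unit 2 and C6 resist acid cleavage and trifluoroacetylation, and fast anhydride formation keeps the free acid from decarboxylating.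

**Step 12**
Reactants: 17 4',5'',7'',4'''-tetra-O-benzyl-5,7-di-O-methylagathisflavone
Product: 18 7-O-methylagathisflavone (methyl ether on the 8-linked unit; target)
Conditions: BCl3 (excess), C6HMe5, CH2Cl2, −78 → 0 °C; H2O
Reagents that add atoms: none
Why: Lewis-acid ether cleavage: BCl3 with pentamethylbenzene as a non-basic benzyl cation trap removes aryl benzyl ethers at low temperature, and on warming boron chelated between the C4 carbonyl and O5 cleaves the 5-methyl ether, while the 7-methyl ether has no neighbouring carbonyl and ordinary aryl methyl ethers resist BCl3 at 0 °C.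

**Compound list**

1 | apigenin | O=c1cc(-c2ccc(O)cc2)oc2cc(O)cc(O)c12 | starting material
2 | 7,4'-di-O-benzylapigenin | O=c1cc(-c2ccc(OCc3ccccc3)cc2)oc2cc(OCc3ccccc3)cc(O)c12 | intermediate
3 | 7,4'-di-O-benzyl-6-iodoapigenin | O=c1cc(-c2ccc(OCc3ccccc3)cc2)oc2cc(OCc3ccccc3)c(I)c(O)c12 | intermediate
4 | 5,7,4'-tri-O-benzyl-6-iodoapigenin | O=c1cc(-c2ccc(OCc3ccccc3)cc2)oc2cc(OCc3ccccc3)c(I)c(OCc3ccccc3)c12 | intermediate
5 | 3,5-dimethoxyphenol | COc1cc(O)cc(OC)c1 | starting material
6 | 1,3-dimethoxy-5-(methoxymethoxy)benzene | COCOc1cc(OC)cc(OC)c1 | intermediate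
7 | [2,4-dimethoxy-6-(methoxymethoxy)phenyl]lithium | [Li]c1c(OC)cc(OC)cc1OCOC | intermediate
8 | 2-[2,4-dimethoxy-6-(methoxymethoxy)phenyl]-4,4,5,5-tetramethyl-1,3,2-dioxaborolane | COCOc1cc(OC)cc(OC)c1B1OC(C)(C)C(C)(C)O1 | intermediate
9 | 5,7,4'-tri-O-benzyl-6-[2,4-dimethoxy-6-(methoxymethoxy)phenyl]apigenin | COCOc1cc(OC)cc(OC)c1-c1c(OCc2ccccc2)cc2oc(-c3ccc(OCc4ccccc4)cc3)cc(=O)c2c1OCc1ccccc1 | intermediate
10 | 5,7,4'-tri-O-benzyl-6-(2-hydroxy-4,6-dimethoxyphenyl)apigenin | Oc1cc(OC)cc(OC)c1-c1c(OCc2ccccc2)cc2oc(-c3ccc(OCc4ccccc4)cc3)cc(=O)c2c1OCc1ccccc1 | intermediate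
11 | 1-(benzyloxy)-4-ethynylbenzene | C#Cc1ccc(OCc2ccccc2)cc1 | starting material
12 | lithium [4-(benzyloxy)phenyl]acetylide | [Li]C#Cc1ccc(OCc2ccccc2)cc1 | intermediate
13 | allyl 3-[4-(benzyloxy)phenyl]propiolate | C=CCOC(=O)C#Cc1ccc(OCc2ccccc2)cc1 | intermediate
14 | allyl (Z)-3-[4-(benzyloxy)phenyl]-3-[2-(5'',7'',4'''-tri-O-benzylapigenin-6''-yl)-3,5-dimethoxyphenoxy]acrylate | COc1cc(OC)cc(O/C(=C\C(=O)OCC=C)c2ccc(OCc3ccccc3)cc2)c1-c1c(OCc2ccccc2)cc2oc(-c3ccc(OCc4ccccc4)cc3)cc(=O)c2c1OCc1ccccc1 | intermediate
15 | (Z)-3-[4-(benzyloxy)phenyl]-3-[2-(5'',7'',4'''-tri-O-benzylapigenin-6''-yl)-3,5-dimethoxyphenoxy]acrylic acid | COc1cc(OC)cc(O/C(=C\C(=O)O)c2ccc(OCc3ccccc3)cc2)c1-c1c(OCc2ccccc2)cc2oc(-c3ccc(OCc4ccccc4)cc3)cc(=O)c2c1OCc1ccccc1 | intermediate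
16 | mixed anhydride of 15 with trifluoroacetic acid | COc1cc(OC)cc(O/C(=C\C(=O)OC(=O)C(F)(F)F)c2ccc(OCc3ccccc3)cc2)c1-c1c(OCc2ccccc2)cc2oc(-c3ccc(OCc4ccccc4)cc3)cc(=O)c2c1OCc1ccccc1 | intermediate
17 | 4',5'',7'',4'''-tetra-O-benzyl-5,7-di-O-methylagathisflavone | COc1cc(OC)c2c(=O)cc(-c3ccc(OCc4ccccc4)cc3)oc2c1-c1c(OCc2ccccc2)cc2oc(-c3ccc(OCc4ccccc4)cc3)cc(=O)c2c1OCc1ccccc1 | intermediate
18 | 7-O-methylagathisflavone | COc1cc(O)c2c(=O)cc(-c3ccc(O)cc3)oc2c1-c1c(O)cc2oc(-c3ccc(O)cc3)cc(=O)c2c1O | target

**Step count**

Total step count: 12.
Longest linear sequence: 9 steps from apigenin (steps 1, 2, 3, 6, 7, 9, 10, 11, 12).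

**Steps most likely to fail**

**Step 6.**
- Risk: transmetalation onto a palladium centre flanked by two benzyloxy groups may be so slow that protodeboronation of the 2,6-dioxygenated boronate and hydrodeiodination of the iodide win.
- Fallback: setting out from 6, the lithiation of step 5 is repeated to 7. This is transmetalated with ZnCl2 in THF to [2,4-dimethoxy-6-(methoxymethoxy)phenyl]zinc chloride F1. A Negishi coupling of it with iodide 4 (Pd2(dba)3, RuPhos, THF, 70 °C) runs without water or base, so no proton source can strip the metal. It comes back to the route at 9.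

**Step 9.**
- Risk: the conjugate addition may stall or reverse, because the phenoxide sits next to a bulky flavonyl group and the alkyne is deactivated by its para-benzyloxy donor. Prolonged heating with base may also erode the material.
- Fallback: setting out from 13, hydroiodination (NaI, AcOH, 110 °C, anti addition) gives allyl (Z)-3-[4-(benzyloxy)phenyl]-3-iodoacrylate F2. An Ullmann-type C–O vinylation of phenol 10 with it (CuI, N,N-dimethylglycine, Cs2CO3, dioxane, 80 °C) replaces iodide with retention of geometry. It comes back to the route at 14.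

**Step 11.**
- Risk: three things may compete with ring closure in the acidic medium. These are protodecarboxylation through the C3-protonated oxocarbenium ion, acid loss of the benzyl ether next to the unit 2 carbonyl, and intermolecular trifluoroacetylation at C6.
- Fallback: setting out from 15, 1-chloro-N,N,2-trimethylprop-1-en-1-amine in CH2Cl2 at 0 °C converts the acid under neutral conditions into (Z)-3-[4-(benzyloxy)phenyl]-3-[2-(5'',7'',4'''-tri-O-benzylapigenin-6''-yl)-3,5-dimethoxyphenoxy]acryloyl chloride F3. This is taken up in (CF3)2CHOH at rt, a hydrogen-bond-donor medium known to promote intramolecular Friedel–Crafts acylation of acid chlorides without added Lewis or Brønsted acid and without any trifluoroacetylating agent. The same C4–C4a bond forms, and the route is rejoined at 17.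

**Further compounds**

F1 | step 6 | [2,4-dimethoxy-6-(methoxymethoxy)phenyl]zinc chloride | COCOc1cc(OC)cc(OC)c1[Zn]Cl
F2 | step 9 | allyl (Z)-3-[4-(benzyloxy)phenyl]-3-iodoacrylate | I/C(=C\C(=O)OCC=C)c1ccc(OCc2ccccc2)cc1
F3 | step 11 | (Z)-3-[4-(benzyloxy)phenyl]-3-[2-(5'',7'',4'''-tri-O-benzylapigenin-6''-yl)-3,5-dimethoxyphenoxy]acryloyl chloride | COc1cc(OC)cc(O/C(=C\C(=O)Cl)c2ccc(OCc3ccccc3)cc2)c1-c1c(OCc2ccccc2)cc2oc(-c3ccc(OCc4ccccc4)cc3)cc(=O)c2c1OCc1ccccc1
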